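All runs come from a simulation with made-up constants; noise was put on by code.

The time the meeting had to answer for was 4.0 min, in a closed, stirred, isothermal flask.

| setting | midnight | winter | flask |
|---|---|---|---|
| E | 9.5 mM | 38 mM | 19 mM |
| Z | 1.9 mM | 1.9 mM | 1.90 mM |
| L | 0.36 mol% | 0.36 mol% | 0.36 mol% |
| remark | run made earlier | run made earlier |  |
| time |  |  | 4.0 min |

| run | time / min | Q / % | E / % |
|---|---|---|---|
| midnight | 0.333 | 1.1 | 94.5 |
| midnight | 0.667 | 4.1 | 88.8 |
| midnight | 1.00 | 12.3 | 77.7 |
| midnight | 2.00 | 47.3 | 38.9 |
| midnight | 4.00 | 80.3 | 4.0 |
| winter | 0.333 | 9.4 | 87.5 |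
| winter | 1.00 | 73.3 | 21.8 |
| winter | 2.00 | 95.0 | 0.9 |
| winter | 3.00 | 96.1 | 0.1 |
| winter | 4.00 | 95.1 | 0 |

(each reading ± 0.5 percentage points)

- the average divides the monomer in chains by the number of chains begun, living and dead together
- the earlier runs do not show the number of chains; that part of a forecast is a guess

1. average number of monomer units in a chain (chains begun, living or dead) at 4.0 min
2. part of the E that has reacted at 4.0 min

The first speaker noted that E falls slowly at first and then steepens in both runs, and she read the late pseudo-first-order slope, the fall of ln E per minute: 1.14 min⁻¹ in the midnight run, 3.19 min⁻¹ in the winter run. She argued that if this slope counts living chains, each taking up E with one fixed constant, then Q over the slope follows chain length. For the midnight run this reads 0.402 M·s, and she called it the gauge, the amount of Q divided by the late slope.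

The second speaker observed that the flask's 19 mM of E is the geometric mean of the two runs, so he took the same mean of the slopes, 1.90 min⁻¹. Counting the charged E as Q, he got a flask gauge of 0.600 M·s. Then he went round again: at the last readings E plus Q falls short by 1.49 mM in the midnight run and 1.86 mM in the winter run, and the geometric mean of these leaves 17.3 mM of Q and a gauge of 0.546 M·s. By his reckoning, with one scale from gauge to length for both, the flask's chains should be longer than those of the midnight run by a factor of 1.36. That is a ratio, not a length, since the earlier runs do not show the number of chains.

The forecast was then tabled: an average of 250 units per chain and 99.7 % of the E reacted, with the remark “Chains are a guess”.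

The simulation gives the flask an average of 1120 units per chain and 99.9 % of the E reacted.

    E + G → X + Q (k = 0.588 M⁻¹ s⁻¹)
    E + X → Q + X, rate k2*[X]*[E] (k = 2380 M⁻¹ s⁻¹)
    Z + E → D (k = 1.40 M⁻¹ s⁻¹)
    L → G (k = 0.0119 s⁻¹)

The flask's average is 4.48 times the forecast's, and at 4.00 min the flask holds the living end X at 0.0156 mM beside more of the initiator G, at 0.0489 mM. Dividing the flask's average by the gauge reckoned for it gives a scale of 2040 M⁻¹ s⁻¹. Applied to the gauge of the midnight run, that scale gives 820, and the midnight run at the time of its last reading, without the scatter, has an average of 914.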